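## Structural features

The target is a flavone: benzene ring A is fused through C4a and C8a to the 4-pyranone ring C, and ring C carries the 3,4,5-trimethoxyphenyl ring B at C2 through the C2–C1' bond. Ring A is hexasubstituted, with hydroxyls at C5 and C7, methoxyls at C6 and C8, the ring oxygen O1 on C8a and the carbonyl carbon C4 on C4a, so five adjacent ring carbons bear oxygen. There is no stereocentre, so all questions are of regiochemistry and functional-group tolerance. The sensitive parts are the electron-rich polyphenolic ring A (easily oxidised to quinones once its hydroxyls are free), the aryl methyl ethers (cleaved by strong Lewis or mineral acids) and the C2=C3 bond (reducible under forcing hydrogenation). Ring C can open and reclose, but the opened form has a ring A that is symmetric about the axis through C4a and C7, so this equilibration is degenerate and the oxygens that become O1 and 5-OH are interchangeable until ring C closes. The real difficulty is twofold: telling three hydroxyl-level oxygens (O1, 5-OH, 7-OH) from two methoxyls on one ring, and making the C4–C4a bond at a carbon whose neighbours C5 and C8a both carry oxygen. The key step uses exactly these features: C2, C3 and C4 are a 1,3-dioxygenated three-carbon chain between C1' and C4a, a latent 1,3-diketone that an isoxazole can carry, and the double ortho-oxygenation around C4a, which hinders carbonyl chemistry at C4, is what keeps an aryl nitrile oxide centred on C4 from dimerising.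

## Logic of the disconnections

13 ⇒ 12. The O1–C2 bond is cut and the C4 carbonyl oxygen is exchanged for an amino group on the same carbon. Closing ring C by acid cyclodehydration of a 1,3-dicarbonyl equivalent onto an ortho phenol is the most reliable way to finish a flavone. The gain is that ring A becomes symmetric, so either ortho hydroxyl of 12 gives the same product. The forward step needs acid mild enough to spare five methyl ethers, and the nitrogen must leave by hydrolysis.

12 ⇒ 11. In the backward sense the N–O bond and three O–CH2Ph bonds are re-formed. All four are cleaved by one hydrogenation, so 11 carries neither a free phenol nor a carbonyl group and is robust. The demand is that hydrogenation stops at 12 without saturating its C=C bond, and that the oxidation-prone 12 is carried on without isolation.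

11 ⇒ 9 + 10. The C3–C4 bond and the O–C2 bond are cut. This is the convergent cut: it separates the two aromatic halves, and 10 is purchased. The C3–C4 bond is made at a linear, sterically accessible sp carbon, not by nucleophilic attack on a carbonyl buried between two ortho substituents. The forward step must give the 3,5-disubstituted heterocycle, and 9 must survive the heating needed.

9 ⇒ 8 ⇒ 7 ⇒ 6. No skeletal bond is cut. The dipole is traced back through dehydrochlorination, chlorination and condensation to a carbonyl group at C4. The demand is that chlorination occurs only at the oxime carbon, which is secured because ring A of 7 has no unsubstituted position.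

6 ⇒ 5. The C4–C4a bond is cut. The ring position concerned is the only free one in 5 and is ortho to two alkoxy groups and para to a third. The gain is a pentaalkoxybenzene with a mirror plane. The electrophile must be small and free of strong Lewis acid so that benzyl and methyl ethers survive. Placing this step on 5 and not on 4 saves one step, and 4 never has to be isolated.

5 ⇒ 4 ⇒ 3. Two O–benzyl bonds are cut, then the two aryl C–O bonds at the carbons that become C5 and C8a. Oxygen is introduced where halogen can be directed, which reduces the problem to a dibromide. The forward step needs a double hydroxylation of an electron-rich dibromide, and O-alkylation must win over C-alkylation of the ambident anion of 4.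

3 ⇒ 2 ⇒ 1. Two C–Br bonds and one O–benzyl bond are cut. The two methoxy groups of 2 direct electrophiles to exactly the two positions needed, and the benzyl ether marks the central oxygen for removal at the end. Bromination must avoid the position para to the benzyloxy group, which is expected because that flanked group is twisted out of conjugation.

## Other disconnections considered

Alternative 1: The cut is C8–C8a, with ring A traced back to a four-membered ring.
- **Forward key step:** the 5-metalated pyranone from 5-bromo-2-(3,4,5-trimethoxyphenyl)-4H-pyran-4-one A4 would add to the mixed squarate 3-tert-butoxy-4-methoxycyclobut-3-ene-1,2-dione A3 to give the 4-hydroxycyclobutenone A2. Heating A2 would open the four-membered ring, and the ketene carbon would close onto the pyranone carbon that becomes C8a in a 6π electrocyclisation. Enolisation would give the hydroquinone A1, 7-tert-butoxy-5,8-dihydroxy-6-methoxy-2-(3,4,5-trimethoxyphenyl)-4H-chromen-4-one.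
- **In favour:** every ring A oxygen arrives already differentiated, no electrophilic substitution on a crowded arene is needed, and the ring-forming event is unimolecular with no regiochemical choice once A2 exists.
- **Against:** A1 is a 5,8-hydroquinone prone to oxidation. It still needs selective O-methylation at C8 beside the chelated 5-hydroxyl and acid removal of the tert-butyl group. Addition to A3 must distinguish two carbonyls that differ only in the size of the neighbouring alkoxy group, and metalation of A4 competes with conjugate addition to the pyranone.
- **Comparison:** on structure, alternative 1 is the better plan for differentiating the ring A oxygens and would extend to unsymmetrical ring A patterns, whereas the chosen plan leans on the symmetry of ring A. On mechanism both are thermal pericyclic processes; the chosen one settles its regiochemistry through the terminal alkyne, while alternative 1 moves its regiochemical question into a carbonyl addition with weaker control. On step economy the two are roughly equal at best, since A3 and A4 both have to be made and two steps follow A1.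

Alternative 2: The cuts are C2–C1' and C2–C3, with carbon monoxide A8 supplying C2.
- **Forward key step:** zerovalent palladium would add to 5-iodo-1,2,3-trimethoxybenzene A7, insert A8 to give an aroylpalladium species, and couple it with the enolate of 1-[2,4,6-tris(benzyloxy)-3,5-dimethoxyphenyl]ethan-1-one A6 to give the diketone A5. Hydrogenolysis and acid would then give 13.
- **In favour:** the diketone oxidation level is reached directly, with no nitrogen to introduce and remove. The end game from A5 needs no N–O cleavage or hydrolysis, which is better than the chosen plan. The sequence is about two steps shorter (no oxime, no dipole), and A7 is as accessible as 10.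
- **Against:** A8 is a toxic gas, which runs against the aim of a safe route even with ex situ generation. A6 requires acetylation of 5 at its hindered position, where the Lewis acids of a Friedel–Crafts acylation threaten benzyl and methyl ethers. A5 is more acidic than A6, so its enolate may bind palladium or be acylated again. Direct arylation without insertion of A8 also competes.
- **Comparison:** on structure the two plans are equal, as both use the same symmetric, tris-benzylated ring A. On mechanism, alternative 2 makes two bonds at C2 through organometallic steps that need catalyst, base and gas, while the chosen cycloaddition needs no reagent at all. On step economy alternative 2 is better; on safety and on access to the ring A partner the chosen plan is better.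

Alternative 3: The cuts are C4–C4a, O1–C8a and O1–C2, with ring A as an aryne.
- **Forward key step:** fluoride would release the aryne from 3-(benzyloxy)-2,4-dimethoxy-5-[(trifluoromethanesulfonyl)oxy]-6-(trimethylsilyl)phenyl pivalate A10. The carboxylate of 3-(3,4,5-trimethoxyphenyl)propiolic acid A11 would add through oxygen at the carbon that becomes C8a, and the aryl anion at C4a would take the acyl group (net C–O insertion). The phenoxide would then close ring C by conjugate addition to give 7-(benzyloxy)-6,8-dimethoxy-4-oxo-2-(3,4,5-trimethoxyphenyl)-4H-chromen-5-yl pivalate A9.
- **In favour:** this is the most convergent plan. Ring C forms in one operation at the flavone oxidation level with no separate cyclodehydration, which is better than the chosen plan, and A11 is simple.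
- **Against:** A10 is a hexasubstituted benzene with five different kinds of substituent and would take more steps than the whole ring A sequence here. The aryne is flanked by oxygen on both sides, so the direction of carboxylate addition rests only on the difference between pivaloyloxy and methoxy, and the wrong sense gives an isomeric flavone. The ortho pivalate can transfer its acyl group to the aryl anion, a five-membered closure competes with the six-membered one, and A9 needs two different deprotections.
- **Comparison:** on structure, alternative 3 gives up the symmetry of ring A and then has to control it, while the chosen plan keeps it to the end. On mechanism both avoid carbonyl addition at the hindered C4, which is an equal point. On step economy the key operation is shorter but the overall count is expected to be clearly longer.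

Key step: step 7

Assumption: 2,6-dimethoxyphenol and 5-ethynyl-1,2,3-trimethoxybenzene are purchased. Every ring A intermediate keeps a mirror plane through the carbons that become C4a and C7, so its two ortho oxygens are equivalent.

## Route

Step 1
Reactants: 1 2,6-dimethoxyphenol (syringol)
Product: 2 2-(benzyloxy)-1,3-dimethoxybenzene
Conditions: BnBr, K2CO3, acetone, reflux
Reagents that add atoms: benzyl bromide, BrCc1ccccc1
Why: Williamson O-alkylation of the phenoxide (SN2 on a benzylic bromide); the benzyl ether marks the central oxygen, which becomes the 7-hydroxyl, for removal in the final hydrogenolysis while the two methyl ethers stay.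

Step 2
Reactants: 2 2-(benzyloxy)-1,3-dimethoxybenzene
Product: 3 3-(benzyloxy)-1,5-dibromo-2,4-dimethoxybenzene
Conditions: NBS (2.1 equiv), MeCN, 0 °C to rt
Reagents that add atoms: N-bromosuccinimide, BrN1C(=O)CCC1=O
Why: Electrophilic aromatic bromination: the two positions ortho to one methoxy and para to the other are strongly activated, whereas the position para to the central benzyloxy group is not, because that flanked group is twisted out of conjugation. The second bromine should therefore enter the mirror-image site of the first, and the unactivated benzyl ring is left alone.

Step 3
Reactants: 3 3-(benzyloxy)-1,5-dibromo-2,4-dimethoxybenzene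
Product: 5 1,3,5-tris(benzyloxy)-2,4-dimethoxybenzene, via 5-(benzyloxy)-4,6-dimethoxyresorcinol 4 (not isolated)
Conditions: Pd2(dba)3 (cat.), tBuXPhos, KOH, 1,4-dioxane/H2O, 100 °C, Ar; then BnBr, n-Bu4NBr, 60 °C
Reagents that add atoms: potassium hydroxide, [K+].[OH-]; benzyl bromide, BrCc1ccccc1
Why: Palladium-catalysed hydroxylation of aryl bromides with KOH (Buchwald-type C–O coupling: oxidative addition to zerovalent palladium, bromide–hydroxide exchange, C–O reductive elimination enforced by the bulky biaryl phosphine) gives the bis(phenoxide) of 4, which is O-benzylated in the same pot by Williamson alkylation under phase-transfer conditions. Keeping 4 as its salt under argon avoids handling an oxidation-prone polyphenol, and ion pairing with the quaternary ammonium cation should favour O- over C-alkylation.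

Step 4
Reactants: 5 1,3,5-tris(benzyloxy)-2,4-dimethoxybenzene
Product: 6 2,4,6-tris(benzyloxy)-3,5-dimethoxybenzaldehyde
Conditions: POCl3, DMF, 0 °C to 70 °C; then aq NaOAc
Reagents that add atoms: N,N-dimethylformamide, CN(C)C=O; water, O
Why: Vilsmeier–Haack formylation: the chloroiminium ion attacks the only unsubstituted ring carbon, which is ortho to two benzyloxy groups and para to the third, and aqueous acetate hydrolyses the aryl iminium salt to the aldehyde. The electrophile is small and no strong Lewis acid is present, so benzyl and methyl ethers should survive.

Step 5
Reactants: 6 2,4,6-tris(benzyloxy)-3,5-dimethoxybenzaldehyde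
Product: 7 (E)-2,4,6-tris(benzyloxy)-3,5-dimethoxybenzaldehyde oxime
Conditions: NH2OH·HCl, NaOAc, EtOH/H2O, 70 °C
Reagents that add atoms: hydroxylamine hydrochloride, NO.Cl
Why: Condensation of the aldehyde with hydroxylamine (addition–elimination) under acetate buffering; the aldehyde cannot enolise or self-condense. The E oxime is expected, and its geometry is of no consequence for the next step.

Step 6
Reactants: 7 (E)-2,4,6-tris(benzyloxy)-3,5-dimethoxybenzaldehyde oxime
Product: 9 2,4,6-tris(benzyloxy)-3,5-dimethoxybenzonitrile oxide, via hydroximoyl chloride 8 (not isolated)
Conditions: NCS, DMF, rt; then Et3N, Et2O, 0 °C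
Reagents that add atoms: none
Why: Chlorination of the aldoxime at carbon by NCS gives the hydroximoyl chloride 8, and triethylamine removes HCl in a 1,3-elimination to the nitrile oxide (the standard Huisgen generation). Ring A has no free position, so NCS can react only at the oxime; the two ortho-benzyloxy groups shield the dipole carbon, so 9 should be persistent enough to be washed, concentrated cold and used as a discrete reagent.

Step 7
Reactants: 9 2,4,6-tris(benzyloxy)-3,5-dimethoxybenzonitrile oxide; 10 5-ethynyl-1,2,3-trimethoxybenzene
Product: 11 3-[2,4,6-tris(benzyloxy)-3,5-dimethoxyphenyl]-5-(3,4,5-trimethoxyphenyl)isoxazole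
Conditions: 10 (1.5 equiv), toluene, 80 °C, Ar
Reagents that add atoms: none
Why: This is a thermal 1,3-dipolar (Huisgen) cycloaddition of a nitrile oxide to a terminal alkyne, a concerted but asynchronous six-electron process in which the dipole carbon (future C4) bonds to the terminal alkyne carbon (future C3) and the dipole oxygen to the aryl-bearing alkyne carbon (future C2). The closest known reaction type is the addition of mesitonitrile oxide and other 2,6-disubstituted benzonitrile oxides to arylacetylenes, which gives 3,5-diarylisoxazoles. The isoxazole ring is closed by the intermolecular cycloaddition itself, both ring bonds forming in one transition state and the product being aromatic at once, so no separate cyclisation or oxidation is involved. No stereocentre is created. The selectivity needed is regiochemical, 3,5- against 3,4-disubstitution: the bulky, di-ortho-substituted aryl group on the dipole carbon goes to the unsubstituted alkyne terminus, and the larger frontier-orbital coefficient of a monosubstituted arylacetylene sits at that terminus. Chemoselectivity against dimerisation to the furoxan comes from the two ortho-benzyloxy groups, which block the approach of a second bulky dipole but not of the slim alkyne CH. The temperature is kept moderate so that thermal rearrangement of the hindered nitrile oxide to the isocyanate should not compete. An excess of the purchased partner 10 compensates for the rate lost to hindrance.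

Step 8
Reactants: 11 3-[2,4,6-tris(benzyloxy)-3,5-dimethoxyphenyl]-5-(3,4,5-trimethoxyphenyl)isoxazole
Product: 13 5,7-dihydroxy-6,8,3',4',5'-pentamethoxyflavone, via enaminone triol 12 (not isolated)
Conditions: H2 (1 atm), 10% Pd/C, THF/MeOH, rt; filter under Ar; then 2 M aq HCl, 70 °C
Reagents that add atoms: water, O
Why: Hydrogenolysis over Pd/C cleaves the weak isoxazole N–O bond to the vinylogous amide 12 and the three O-benzyl bonds in one operation (reductive isoxazole opening to a β-enaminone). In aqueous acid a phenolic oxygen ortho to the side chain adds to the ring B carbonyl carbon in a six-membered closure, water is lost, and the C4 iminium is hydrolysed to the carbonyl, as in the cyclodehydration that ends a Baker–Venkataraman flavone synthesis. The two ortho hydroxyls are equivalent, so only one flavone can form, and dilute HCl should leave the methyl ethers intact.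

## Compound list

1 | 2,6-dimethoxyphenol (syringol) | COc1cccc(OC)c1O | starting material
2 | 2-(benzyloxy)-1,3-dimethoxybenzene | COc1cccc(OC)c1OCc1ccccc1 | intermediate
3 | 3-(benzyloxy)-1,5-dibromo-2,4-dimethoxybenzene | COc1c(Br)cc(Br)c(OC)c1OCc1ccccc1 | intermediate
4 | 5-(benzyloxy)-4,6-dimethoxyresorcinol (5-(benzyloxy)-4,6-dimethoxybenzene-1,3-diol; present in the flask as its dipotassium salt) | COc1c(O)cc(O)c(OC)c1OCc1ccccc1 | intermediate (not isolated)
5 | 1,3,5-tris(benzyloxy)-2,4-dimethoxybenzene | COc1c(OCc2ccccc2)cc(OCc2ccccc2)c(OC)c1OCc1ccccc1 | intermediate
6 | 2,4,6-tris(benzyloxy)-3,5-dimethoxybenzaldehyde | O=Cc1c(OCc2ccccc2)c(OC)c(OCc2ccccc2)c(OC)c1OCc1ccccc1 | intermediate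
7 | (E)-2,4,6-tris(benzyloxy)-3,5-dimethoxybenzaldehyde oxime | O/N=C/c1c(OCc2ccccc2)c(OC)c(OCc2ccccc2)c(OC)c1OCc1ccccc1 | intermediate
8 | (Z)-2,4,6-tris(benzyloxy)-N-hydroxy-3,5-dimethoxybenzenecarboximidoyl chloride (hydroximoyl chloride) | O/N=C(\Cl)c1c(OCc2ccccc2)c(OC)c(OCc2ccccc2)c(OC)c1OCc1ccccc1 | intermediate (not isolated)
9 | 2,4,6-tris(benzyloxy)-3,5-dimethoxybenzonitrile oxide | [O-][N+]#Cc1c(OCc2ccccc2)c(OC)c(OCc2ccccc2)c(OC)c1OCc1ccccc1 | intermediate
10 | 5-ethynyl-1,2,3-trimethoxybenzene | C#Cc1cc(OC)c(OC)c(OC)c1 | starting material
11 | 3-[2,4,6-tris(benzyloxy)-3,5-dimethoxyphenyl]-5-(3,4,5-trimethoxyphenyl)isoxazole | COc1cc(-c2cc(-c3c(OCc4ccccc4)c(OC)c(OCc4ccccc4)c(OC)c3OCc3ccccc3)no2)cc(OC)c1OC | intermediate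
12 | (Z)-3-amino-3-(2,4,6-trihydroxy-3,5-dimethoxyphenyl)-1-(3,4,5-trimethoxyphenyl)prop-2-en-1-one (enaminone triol) | N/C(=C\C(=O)c1cc(OC)c(OC)c(OC)c1)c1c(O)c(OC)c(O)c(OC)c1O | intermediate (not isolated)
13 | 5,7-dihydroxy-6,8,3',4',5'-pentamethoxyflavone | COc1cc(-c2cc(=O)c3c(O)c(OC)c(O)c(OC)c3o2)cc(OC)c1OC | target

## Step count and least certain steps

Total step count: 8. Longest linear sequence: 8 steps (1 to 13); 10 is purchased and enters at step 7.

**Step 7 (key step).**
- **Risk:** the cycloaddition may be slow, because the dipole carbon is shielded by two ortho-benzyloxy groups and an electron-rich arylacetylene is only a moderate dipolarophile. Prolonged heating would then let thermal rearrangement of the nitrile oxide to the isocyanate compete and could erode the 3,5-regioselectivity.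
- **Fallback:** this sets out from 9. Cycloaddition to purchased 3,4,5-trimethoxystyrene (C=Cc1cc(OC)c(OC)c(OC)c1), an alkene that should react faster and place its aryl group at C5 for the same steric and electronic reasons, would give racemic 3-[2,4,6-tris(benzyloxy)-3,5-dimethoxyphenyl]-5-(3,4,5-trimethoxyphenyl)-4,5-dihydroisoxazole F1. Dehydrogenation of the isoxazoline with activated MnO2 in hot toluene then comes back to the route at 11.

**Step 3.**
- **Risk:** the second hydroxylation may stall once the first phenoxide has made the arene more electron-rich, and hydrodebromination may compete. In the benzylation stage, alkylation at the carbon between the two phenoxide oxygens may compete with O-alkylation in the aqueous medium.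
- **Fallback:** this sets out from 3. Double Miyaura borylation (B2pin2, Pd(dppf)Cl2, KOAc, 1,4-dioxane, 90 °C) would give 2,2'-[5-(benzyloxy)-4,6-dimethoxy-1,3-phenylene]bis(4,4,5,5-tetramethyl-1,3,2-dioxaborolane) F2. Oxidation (H2O2, NaOH, THF/H2O, 0 °C) and acidification would give 4, here isolated. Benzylation in an aprotic medium (BnBr, K2CO3, DMF) comes back to the route at 5.

**Step 4.**
- **Risk:** electrophilic attack may be sluggish, because the two benzyloxy groups flanking the free position are each buttressed by a methoxy neighbour and shield it. Forcing the reaction risks loss of benzyl groups to the acidic chlorophosphorus medium.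
- **Fallback:** this sets out from 4, isolated by acidifying the step 3 mixture before any benzyl bromide is added. Vilsmeier formylation at the free-phenol stage (POCl3, DMF, MeCN, 0 °C to rt, aqueous hydrolysis), where the hydroxyls are stronger and smaller donors, would give 4-(benzyloxy)-2,6-dihydroxy-3,5-dimethoxybenzaldehyde F3. Double O-benzylation (BnBr, K2CO3, DMF, 60 °C) comes back to the route at 6.

**Step 8.**
- **Risk:** the rates of the two hydrogenolyses may be mismatched. The benzyl ethers should cleave readily, but N–O cleavage of a 3,5-diarylisoxazole bearing a di-ortho-substituted aryl group may lag, and pushing for completion invites saturation of the enaminone C=C bond. The debenzylated intermediates are also open to air oxidation.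
- **Fallback:** this sets out from 11. Reductive N–O cleavage with Mo(CO)6 in wet MeCN at 80 °C, which leaves benzyl ethers alone, would give (Z)-3-amino-3-[2,4,6-tris(benzyloxy)-3,5-dimethoxyphenyl]-1-(3,4,5-trimethoxyphenyl)prop-2-en-1-one F4. A short hydrogenolysis (H2, 10% Pd/C) that now has only O-benzyl bonds to cleave comes back to the route at 12, which is cyclised with aqueous HCl as in step 8.

## Further compounds

F1 | step 7 | 3-[2,4,6-tris(benzyloxy)-3,5-dimethoxyphenyl]-5-(3,4,5-trimethoxyphenyl)-4,5-dihydroisoxazole (racemic) | COc1cc(C2CC(c3c(OCc4ccccc4)c(OC)c(OCc4ccccc4)c(OC)c3OCc3ccccc3)=NO2)cc(OC)c1OC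
F2 | step 3 | 2,2'-[5-(benzyloxy)-4,6-dimethoxy-1,3-phenylene]bis(4,4,5,5-tetramethyl-1,3,2-dioxaborolane) | COc1c(B2OC(C)(C)C(C)(C)O2)cc(B2OC(C)(C)C(C)(C)O2)c(OC)c1OCc1ccccc1
F3 | step 4 | 4-(benzyloxy)-2,6-dihydroxy-3,5-dimethoxybenzaldehyde | O=Cc1c(O)c(OC)c(OCc2ccccc2)c(OC)c1O
F4 | step 8 | (Z)-3-amino-3-[2,4,6-tris(benzyloxy)-3,5-dimethoxyphenyl]-1-(3,4,5-trimethoxyphenyl)prop-2-en-1-one | N/C(=C\C(=O)c1cc(OC)c(OC)c(OC)c1)c1c(OCc2ccccc2)c(OC)c(OCc2ccccc2)c(OC)c1OCc1ccccc1
A1 | alternative 1 | 7-tert-butoxy-5,8-dihydroxy-6-methoxy-2-(3,4,5-trimethoxyphenyl)-4H-chromen-4-one | COc1cc(-c2cc(=O)c3c(O)c(OC)c(OC(C)(C)C)c(O)c3o2)cc(OC)c1OC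
A2 | alternative 1 | 2-tert-butoxy-4-hydroxy-3-methoxy-4-[4-oxo-6-(3,4,5-trimethoxyphenyl)-4H-pyran-3-yl]cyclobut-2-en-1-one (racemic) | COC1=C(OC(C)(C)C)C(=O)C1(O)c1coc(-c2cc(OC)c(OC)c(OC)c2)cc1=O
A3 | alternative 1 | 3-tert-butoxy-4-methoxycyclobut-3-ene-1,2-dione | COC1=C(OC(C)(C)C)C(=O)C1=O
A4 | alternative 1 | 5-bromo-2-(3,4,5-trimethoxyphenyl)-4H-pyran-4-one | COc1cc(-c2cc(=O)c(Br)co2)cc(OC)c1OC
A5 | alternative 2 | 1-[2,4,6-tris(benzyloxy)-3,5-dimethoxyphenyl]-3-(3,4,5-trimethoxyphenyl)propane-1,3-dione | COc1cc(C(=O)CC(=O)c2c(OCc3ccccc3)c(OC)c(OCc3ccccc3)c(OC)c2OCc2ccccc2)cc(OC)c1OC
A6 | alternative 2 | 1-[2,4,6-tris(benzyloxy)-3,5-dimethoxyphenyl]ethan-1-one | CC(=O)c1c(OCc2ccccc2)c(OC)c(OCc2ccccc2)c(OC)c1OCc1ccccc1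
A7 | alternative 2 | 5-iodo-1,2,3-trimethoxybenzene | COc1cc(I)cc(OC)c1OC
A8 | alternative 2 | carbon monoxide | [C-]#[O+]
A9 | alternative 3 | 7-(benzyloxy)-6,8-dimethoxy-4-oxo-2-(3,4,5-trimethoxyphenyl)-4H-chromen-5-yl pivalate | COc1cc(-c2cc(=O)c3c(OC(=O)C(C)(C)C)c(OC)c(OCc4ccccc4)c(OC)c3o2)cc(OC)c1OC
A10 | alternative 3 | 3-(benzyloxy)-2,4-dimethoxy-5-[(trifluoromethanesulfonyl)oxy]-6-(trimethylsilyl)phenyl pivalate | COc1c(OCc2ccccc2)c(OC)c(OS(=O)(=O)C(F)(F)F)c([Si](C)(C)C)c1OC(=O)C(C)(C)C
A11 | alternative 3 | 3-(3,4,5-trimethoxyphenyl)propiolic acid | COc1cc(C#CC(=O)O)cc(OC)c1OC
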